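**Retrosynthetic overview**
- The strategy rests on O1 of ring C, which joins the C2 stereocentre to the aromatic carbon C8a of ring A. A preformed C2 carbinol can therefore be arylated at oxygen (O1–C8a) without any bond at C2 being broken.
- Monotesone A ⇐ tris-MOM flavanone (acetal removal) ⇐ cis-chroman-4-ol (C4 oxidation) ⇐ anti-1,3-diol bearing Br on the future C8a (O1–C8a by copper-catalysed O-arylation, closing ring C).
- The diol ⇐ β-hydroxy ketone (1,3-anti reduction of C4=O) ⇐ ring A bromoacetophenone + ring B aldehyde (C2–C3 by a diisopinocampheylboron aldol that sets C2).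
- Ring A ketone from 5-bromoresorcinol (C-acetylation, MOM protection); ring B aldehyde from 3,4-dihydroxybenzaldehyde (4-O-prenylation, MOM protection).
- Ring order: rings A and B are bought as arenes; ring C is the only ring built and is closed in the key step.

Key step: step 7

Remark: (+)-Ipc2BCl is the reagent made from (−)-α-pinene; the usual empirical model for methyl ketone enolates predicts si-face attack on the aldehyde (which gives 3S here), the C2 assignment would be checked on the aldol product by Mosher esters before going on, and if the sense proved opposite the enantiomeric reagent would be used with nothing else changed. The C4 configuration is of no consequence, because the later oxidation removes it. Prenyl = 3-methylbut-2-en-1-yl.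

Step 1
Reactants: 1 5-bromoresorcinol
Product: 3 1-(2-bromo-4,6-dihydroxyphenyl)ethanone, via ketiminium chloride 2 (not isolated)
Conditions: MeCN, ZnCl2 (0.5 equiv), HCl (g), Et2O, 0 °C to rt; then H2O, reflux
Reagents that add atoms: acetonitrile CC#N; water O
Why: Houben–Hoesch acylation, in which the ZnCl2-activated nitrilium electrophile should attack C4 of the resorcinol (para to one hydroxyl, ortho to the other, the usual site, rather than C2 between the hydroxyls) and hydrolysis of the ketiminium salt gives the methyl ketone.

Step 2
Reactants: 3 1-(2-bromo-4,6-dihydroxyphenyl)ethanone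
Product: 4 1-[2-bromo-4,6-bis(methoxymethoxy)phenyl]ethanone
Conditions: NaH (2.2 equiv), MOMCl (2.5 equiv), DMF, 0 °C to rt
Reagents that add atoms: chloromethyl methyl ether (MOMCl) COCCl
Why: Williamson-type O-alkylation of both phenoxides, with NaH chosen so that the hydrogen-bonded ortho hydroxyl is also fully deprotonated and capped.

Step 3
Reactants: 5 3,4-dihydroxybenzaldehyde; 6 prenyl bromide
Product: 7 3-hydroxy-4-(prenyloxy)benzaldehyde
Conditions: NaHCO3 (1.5 equiv), NaI (cat.), DMF, 40 °C
Reagents that add atoms: none
Why: regioselective Williamson etherification, since the 4-hydroxyl para to the formyl group is the more acidic and only its phenoxide forms with the weak base, displacing bromide by SN2 at the primary carbon.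

Step 4
Reactants: 7 3-hydroxy-4-(prenyloxy)benzaldehyde
Product: 8 3-(methoxymethoxy)-4-(prenyloxy)benzaldehyde
Conditions: MOMCl, i-Pr2NEt, CH2Cl2, 0 °C to rt
Reagents that add atoms: chloromethyl methyl ether (MOMCl) COCCl
Why: MOM protection of the remaining phenol by O-alkylation under amine base, giving an acetal that should survive enolborination, carbonate at 110 °C and oxidation.

Step 5
Reactants: 4 1-[2-bromo-4,6-bis(methoxymethoxy)phenyl]ethanone; 8 3-(methoxymethoxy)-4-(prenyloxy)benzaldehyde
Product: 11 (3S)-1-[2-bromo-4,6-bis(methoxymethoxy)phenyl]-3-hydroxy-3-[3-(methoxymethoxy)-4-(prenyloxy)phenyl]propan-1-one, via boron enolate 9 (not isolated), via boron aldolate 10 (not isolated)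
Conditions: (+)-Ipc2BCl, Et3N, Et2O, 0 °C; then 8, −78 to −20 °C; H2O2, MeOH, pH 7 buffer, 0 °C
Reagents that add atoms: none
Why: Paterson-type chiral boron aldol reaction, in which the diisopinocampheylboron enolate of the methyl ketone adds through a cyclic boron-centred transition state and the isopinocampheyl ligands direct it to the si face of the aldehyde, setting C2 as S under reagent control, helped by the bulky twisted aryl ketone and the unhindered aldehyde.

Step 6
Reactants: 11 the (3S)-β-hydroxy ketone
Product: 12 (1S,3S)-1-[2-bromo-4,6-bis(methoxymethoxy)phenyl]-3-[3-(methoxymethoxy)-4-(prenyloxy)phenyl]propane-1,3-diol (anti)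
Conditions: Me4NBH(OAc)3, MeCN/AcOH, −30 to −20 °C; aq. potassium sodium tartrate (KNaC4H4O6)
Reagents that add atoms: none
Why: Evans–Saksena reduction, in which the C3 hydroxyl exchanges onto boron and delivers hydride intramolecularly through a chair six-membered transition state, so the new carbinol (future C4) is set 1,3-anti (S) by the existing C3 centre.

Step 7
Reactants: 12 the anti-(1S,3S)-diol
Product: 13 (2S,4S)-5,7-bis(methoxymethoxy)-2-[3-(methoxymethoxy)-4-(prenyloxy)phenyl]chroman-4-ol (2,4-cis)
Conditions: CuI (10 mol %), 3,4,7,8-tetramethyl-1,10-phenanthroline (20 mol %), Cs2CO3 (2 equiv), toluene, 110 °C, Ar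
Reagents that add atoms: none
Why: Cs2CO3 deprotonates the C2 hydroxyl reversibly and the phenanthroline-ligated CuI (monovalent copper) takes up the alkoxide; this copper alkoxide inserts into the neighbouring C8a–Br bond to give an aryl(alkoxo) complex of trivalent copper held in a seven-membered chelate, and C–O reductive elimination forms O1–C8a and returns monovalent copper. The closest known reaction type is the Ullmann-type copper-catalysed intramolecular O-arylation of secondary alcohols by aryl bromides, which is established for chromans and 2-arylchromans. Ring C closes in a 6-exo mode, the oxygen attacking the sp2 carbon C8a whose C–Br bond lies outside the new six-membered ring. No stereocentre is created: C2 keeps its S configuration because only its O–H bond reacts, and C4 is a spectator. The step needs chemoselectivity between the two hydroxyls, which ring size secures since the C4 hydroxyl could only close a four-membered benzo-fused oxetane, and it needs the carbinol oxidation level at C4 so that no retro-aldol cleavage or dehydration to a chalcone can compete under carbonate at 110 °C. Intramolecularity and the meta placement of both MOM ethers relative to bromine should keep hydrodebromination and intermolecular etherification behind.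

Step 8
Reactants: 13 the (2S,4S)-chroman-4-ol
Product: 14 (2S)-5,7-bis(methoxymethoxy)-2-[3-(methoxymethoxy)-4-(prenyloxy)phenyl]chroman-4-one
Conditions: Dess–Martin periodinane, NaHCO3, CH2Cl2, 0 °C to rt
Reagents that add atoms: none
Why: Dess–Martin oxidation of the benzylic secondary alcohol under bicarbonate buffer should give the chromanone without ionising the acid-sensitive 4-carbinol and without touching C2, which is β to the new carbonyl and not enolisable.

Step 9
Reactants: 14 the tris-MOM flavanone
Product: 15 monotesone A
Conditions: HCl (1.25 M in MeOH, 3–5 equiv), THF, 0 °C to rt, monitored and stopped at full conversion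
Reagents that add atoms: none
Why: acid-catalysed transacetalisation of the three aryl MOM acetals to methanol via oxocarbenium ions should be much faster than SN1 ionisation of the aryl prenyl ether or opening of ring C, so the prenyl ether and the C2 configuration should be retained.

**Compound list**
1 | 5-bromoresorcinol | Oc1cc(O)cc(Br)c1 | starting material
2 | 1-(2-bromo-4,6-dihydroxyphenyl)ethan-1-iminium chloride | CC(=[NH2+])c1c(Br)cc(O)cc1O.[Cl-] | intermediate
3 | 1-(2-bromo-4,6-dihydroxyphenyl)ethanone | CC(=O)c1c(Br)cc(O)cc1O | intermediate
4 | 1-[2-bromo-4,6-bis(methoxymethoxy)phenyl]ethanone | CC(=O)c1c(Br)cc(OCOC)cc1OCOC | intermediate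
5 | 3,4-dihydroxybenzaldehyde | O=Cc1ccc(O)c(O)c1 | starting material
6 | prenyl bromide (1-bromo-3-methylbut-2-ene) | CC(C)=CCBr | starting material
7 | 3-hydroxy-4-(prenyloxy)benzaldehyde | CC(C)=CCOc1ccc(C=O)cc1O | intermediate
8 | 3-(methoxymethoxy)-4-(prenyloxy)benzaldehyde | CC(C)=CCOc1ccc(C=O)cc1OCOC | intermediate
9 | diisopinocampheylboron enolate of 4 | C=C(OB([C@H]1C[C@H]2C[C@H](C2(C)C)[C@@H]1C)[C@H]1C[C@H]2C[C@H](C2(C)C)[C@@H]1C)c1c(Br)cc(OCOC)cc1OCOC | intermediate
10 | diisopinocampheylboron aldolate (O-boryl derivative of 11) | CC(C)=CCOc1ccc([C@@H](OB([C@H]3C[C@H]4C[C@H](C4(C)C)[C@@H]3C)[C@H]3C[C@H]4C[C@H](C4(C)C)[C@@H]3C)CC(=O)c2c(Br)cc(OCOC)cc2OCOC)cc1OCOC | intermediate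
11 | (3S)-1-[2-bromo-4,6-bis(methoxymethoxy)phenyl]-3-hydroxy-3-[3-(methoxymethoxy)-4-(prenyloxy)phenyl]propan-1-one | CC(C)=CCOc1ccc([C@@H](O)CC(=O)c2c(Br)cc(OCOC)cc2OCOC)cc1OCOC | intermediate
12 | anti-(1S,3S)-1-[2-bromo-4,6-bis(methoxymethoxy)phenyl]-3-[3-(methoxymethoxy)-4-(prenyloxy)phenyl]propane-1,3-diol | CC(C)=CCOc1ccc([C@@H](O)C[C@H](O)c2c(Br)cc(OCOC)cc2OCOC)cc1OCOC | intermediate
13 | (2S,4S)-cis-5,7-bis(methoxymethoxy)-2-[3-(methoxymethoxy)-4-(prenyloxy)phenyl]chroman-4-ol | CC(C)=CCOc1ccc([C@@H]2C[C@H](O)c3c(OCOC)cc(OCOC)cc3O2)cc1OCOC | intermediate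
14 | (2S)-5,7-bis(methoxymethoxy)-2-[3-(methoxymethoxy)-4-(prenyloxy)phenyl]chroman-4-one | CC(C)=CCOc1ccc([C@@H]2CC(=O)c3c(OCOC)cc(OCOC)cc3O2)cc1OCOC | intermediate
15 | monotesone A, (2S)-5,7-dihydroxy-2-[3-hydroxy-4-(prenyloxy)phenyl]chroman-4-one | CC(C)=CCOc1ccc([C@@H]2CC(=O)c3c(O)cc(O)cc3O2)cc1O | target

**Step count**
Total step count: 9 steps. Longest linear sequence: 7 steps (steps 1, 2, 5, 6, 7, 8, 9; the ring B branch through steps 3 and 4 is equally long).

**Steps most likely to fail**

The first risk lies in step 7, the key ring closure. The copper cycle may stall because the free 1,3-diol sequesters copper, or the copper alkoxide may lose a β-hydride, which oxidises the carbinol and reduces the C–Br bond. The fallback leaves the Ullmann manifold for palladium-catalysed alkoxide arylation. There a zerovalent palladium–biarylphosphine complex first inserts into C8a–Br, and the bulky ligand then forces C–O reductive elimination ahead of β-hydride loss. Conditions: Pd(OAc)2, 2-di-tert-butylphosphino-2',4',6'-triisopropylbiphenyl, Cs2CO3, toluene, 80 °C. The fallback sets out from 12 and comes back to the route at 13. It makes no compound outside the compound list, which is what the line F0 records.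

The second risk lies in step 5, the aldol reaction. Enolborination of the hindered ketone may be incomplete, hydride transfer from an isopinocampheyl group may reduce the aryl ketone in competition with enolisation, and the facial bias of the diisopinocampheylboron enolate may be too weak, giving low enantiomeric purity at C2. The fallback moves stereocontrol from C–C bond formation to carbonyl reduction. It sets out from 4 and 8: an aldol reaction with LiN(SiMe3)2 (THF, −78 °C) should give racemic 1-[2-bromo-4,6-bis(methoxymethoxy)phenyl]-3-hydroxy-3-[3-(methoxymethoxy)-4-(prenyloxy)phenyl]propan-1-one F1. Dess–Martin oxidation should then give 1-[2-bromo-4,6-bis(methoxymethoxy)phenyl]-3-[3-(methoxymethoxy)-4-(prenyloxy)phenyl]propane-1,3-dione F2. Noyori asymmetric transfer hydrogenation (RuCl[(S,S)-TsDPEN](p-cymene), HCO2H/Et3N, rt to 40 °C) should reduce both carbonyls under catalyst control to the anti-(1S,3S)-diol. The fallback comes back to the route at 12, bypassing step 6. If the hindered ring A carbonyl resists, the mono-reduced product is 11 itself and enters step 6.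

The third risk lies in step 9, the deprotection. Protic acid may ionise the aryl prenyl ether (loss of the prenyl group or addition to the alkene) or open ring C with erosion of C2. The fallback replaces acetal solvolysis by a non-protic acetal-to-silyl-ether exchange. It sets out from 14: TMSOTf/2,2'-bipyridyl (CH2Cl2, 0 °C to rt) should convert the three aryl MOM ethers, through N-(alkoxymethyl)pyridinium intermediates, into (2S)-2-[4-(prenyloxy)-3-(trimethylsilyloxy)phenyl]-5,7-bis(trimethylsilyloxy)chroman-4-one F3. Stirring with water at rt should cleave the aryl silyl ethers, and the fallback comes back to the route at 15.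

**Further compounds**
F0 | step 7 | none | none
F1 | step 5 | racemic 1-[2-bromo-4,6-bis(methoxymethoxy)phenyl]-3-hydroxy-3-[3-(methoxymethoxy)-4-(prenyloxy)phenyl]propan-1-one | CC(C)=CCOc1ccc(C(O)CC(=O)c2c(Br)cc(OCOC)cc2OCOC)cc1OCOC
F2 | step 5 | 1-[2-bromo-4,6-bis(methoxymethoxy)phenyl]-3-[3-(methoxymethoxy)-4-(prenyloxy)phenyl]propane-1,3-dione | CC(C)=CCOc1ccc(C(=O)CC(=O)c2c(Br)cc(OCOC)cc2OCOC)cc1OCOC
F3 | step 9 | (2S)-2-[4-(prenyloxy)-3-(trimethylsilyloxy)phenyl]-5,7-bis(trimethylsilyloxy)chroman-4-one | CC(C)=CCOc1ccc([C@@H]2CC(=O)c3c(O[Si](C)(C)C)cc(O[Si](C)(C)C)cc3O2)cc1O[Si](C)(C)C
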